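**Retrosynthetic overview**
1. Target 22 ⇐ bis-silyl ether 21 (desilylation) ⇐ C8 carbinol 19 (angelate put on with inversion).
2. 19 ⇐ acyclic allylboronate 16: one acid-triggered operation closes the lactone ring (as an α-borylmethyl butenolide, O6–C12) and then the ten-membered ring (intramolecular allylboration, C7–C8), setting C7 and C8.
3. 16 ⇐ ynoate 14 (conjugate hydroalumination/borylmethylation) ⇐ enal 11 + methyl propiolate (catalytic asymmetric alkynylation sets C6).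
4. 11 ⇐ two copies of (Z)-iodobutenol 4 (from but-2-yne-1,4-diol; fixes both trisubstituted alkenes), joined by a Wittig carbon and a B-alkyl Suzuki coupling; C8–C9 from a dioxolanylmethyl Grignard reagent.
5. Ring order: γ-lactone first, carbocycle second, both in step 11.

Assumption: the SMILES is read literally, so in both ring alkenes the two ring carbons are cis (CIP E,E because CH2OH outranks ring CH2) and the centres are 6R,7R,8R; germacrane numbering is used (O6–C12 lactone, C7 ring fusion, C8 ester carbon, C11=C13 methylidene, C14/C15 the CH2OH carbons on C10/C4).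

**Step 1**
Reactants: 1 but-2-yne-1,4-diol
Product: 2 4-{[tert-butyl(diphenyl)silyl]oxy}but-2-yn-1-ol
Conditions: t-BuPh2SiCl (1 equiv), imidazole, DMF, 0 °C → rt; 1 in fourfold excess
Reagents that add atoms: tert-butyl(chloro)diphenylsilane, CC(C)(C)[Si](Cl)(c1ccccc1)c1ccccc1
Why: Statistical monosilylation of a cheap symmetric diol used in excess (silyl ether formation), no stereocentre involved.

**Step 2**
Reactants: 2 4-{[tert-butyl(diphenyl)silyl]oxy}but-2-yn-1-ol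
Product: 4 (2Z)-4-{[tert-butyl(diphenyl)silyl]oxy}-3-iodobut-2-en-1-ol, via vinylalanate 3 (not isolated)
Conditions: NaAlH2(OCH2CH2OMe)2, THF, 0 °C → rt; then I2, −78 → 0 °C
Reagents that add atoms: iodine, II
Why: Hydroxyl-directed trans-hydroalumination puts aluminium on the distal alkyne carbon in a five-membered alanate and iodinolysis with retention gives the vinyl iodide with I cis to CH2OH, which fixes the geometry of both future ring alkenes.

**Step 3**
Reactants: 4 (2Z)-4-{[tert-butyl(diphenyl)silyl]oxy}-3-iodobut-2-en-1-ol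
Product: 5 (2Z)-4-{[tert-butyl(diphenyl)silyl]oxy}-3-iodobut-2-enal
Conditions: MnO2, CH2Cl2, rt, dark
Reagents that add atoms: none
Why: MnO2 oxidises the allylic alcohol selectively under neutral conditions without touching the vinyl iodide or its geometry.

**Step 4**
Reactants: 5 (2Z)-4-{[tert-butyl(diphenyl)silyl]oxy}-3-iodobut-2-enal
Product: 6 tert-butyl{[(2Z)-2-iodopenta-2,4-dien-1-yl]oxy}diphenylsilane
Conditions: Ph3PCH3Br, KN(SiMe3)2, THF, −78 → 0 °C
Reagents that add atoms: methyltriphenylphosphonium bromide, C[P+](c1ccccc1)(c1ccccc1)c1ccccc1.[Br-]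
Why: Wittig methylenation of the aldehyde supplies C3 as a terminal vinyl group; the unstabilised ylide adds to the carbonyl much faster than to the β-iodo carbon.

**Step 5**
Reactants: 6 tert-butyl{[(2Z)-2-iodopenta-2,4-dien-1-yl]oxy}diphenylsilane; 7 (1,3-dioxolan-2-ylmethyl)magnesium bromide
Product: 8 tert-butyl{[(2E)-2-(1,3-dioxolan-2-ylmethyl)penta-2,4-dien-1-yl]oxy}diphenylsilane
Conditions: PdCl2(dppf) (3 mol %), THF, 0 °C → rt
Reagents that add atoms: none
Why: Kumada–Corriu coupling of a vinyl iodide with a primary alkyl Grignard reagent goes with retention at the sp2 carbon and brings in C9 and C8 as a masked aldehyde; the wide-bite-angle ligand makes reductive elimination faster than β-elimination.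

**Step 6**
Reactants: 8 tert-butyl{[(2E)-2-(1,3-dioxolan-2-ylmethyl)penta-2,4-dien-1-yl]oxy}diphenylsilane; 4 (2Z)-4-{[tert-butyl(diphenyl)silyl]oxy}-3-iodobut-2-en-1-ol
Product: 10 (2E,6E)-3,7-bis({[tert-butyl(diphenyl)silyl]oxy}methyl)-8-(1,3-dioxolan-2-yl)octa-2,6-dien-1-ol, via alkylborane 9 (not isolated)
Conditions: 9-BBN-H, THF, 0 °C → rt; then 4, PdCl2(dppf), AsPh3, Cs2CO3, DMF/H2O, rt
Reagents that add atoms: none
Why: 9-BBN adds anti-Markovnikov to the terminal vinyl group only, and B-alkyl Suzuki–Miyaura coupling with a second copy of iodide 4 forms C3–C4 with retention of alkene geometry.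

**Step 7**
Reactants: 10 (2E,6E)-3,7-bis({[tert-butyl(diphenyl)silyl]oxy}methyl)-8-(1,3-dioxolan-2-yl)octa-2,6-dien-1-ol
Product: 11 (2E,6E)-3,7-bis({[tert-butyl(diphenyl)silyl]oxy}methyl)-8-(1,3-dioxolan-2-yl)octa-2,6-dienal
Conditions: MnO2, CH2Cl2, rt
Reagents that add atoms: none
Why: Allylic oxidation of the only free alcohol gives the C6 enal; the acetal and silyl ethers are inert.

**Step 8**
Reactants: 11 (2E,6E)-3,7-bis({[tert-butyl(diphenyl)silyl]oxy}methyl)-8-(1,3-dioxolan-2-yl)octa-2,6-dienal; 12 methyl prop-2-ynoate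
Product: 13 methyl (4R,5E,9E)-6,10-bis({[tert-butyl(diphenyl)silyl]oxy}methyl)-11-(1,3-dioxolan-2-yl)-4-hydroxyundeca-5,9-dien-2-ynoate
Conditions: Me2Zn, (S,S)-ProPhenol (20 mol %), Ph3P=O (40 mol %), toluene, 4 °C
Reagents that add atoms: none
Why: Zinc–ProPhenol-catalysed enantioselective alkynylation of an enal sets C6 (4R here) by catalyst control and brings in C7, C11 and C12; the (S,S) ligand is taken to give the R alcohol, and its antipode would be used if the sense proved opposite.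

**Step 9**
Reactants: 13 methyl (4R,5E,9E)-6,10-bis({[tert-butyl(diphenyl)silyl]oxy}methyl)-11-(1,3-dioxolan-2-yl)-4-hydroxyundeca-5,9-dien-2-ynoate
Product: 14 methyl (4R,5E,9E)-6,10-bis({[tert-butyl(diphenyl)silyl]oxy}methyl)-11-(1,3-dioxolan-2-yl)-4-[(triethylsilyl)oxy]undeca-5,9-dien-2-ynoate
Conditions: Et3SiCl, imidazole, CH2Cl2, 0 °C
Reagents that add atoms: chlorotriethylsilane, CC[Si](Cl)(CC)CC
Why: Silylation keeps the hydroxy ester acyclic until step 11 and removes the free alkoxide that could misdirect the hydroalumination.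

**Step 10**
Reactants: 14 methyl (4R,5E,9E)-6,10-bis({[tert-butyl(diphenyl)silyl]oxy}methyl)-11-(1,3-dioxolan-2-yl)-4-[(triethylsilyl)oxy]undeca-5,9-dien-2-ynoate
Product: 16 methyl (2Z,4R,5E,9E)-6,10-bis({[tert-butyl(diphenyl)silyl]oxy}methyl)-11-(1,3-dioxolan-2-yl)-2-[(4,4,5,5-tetramethyl-1,3,2-dioxaborolan-2-yl)methyl]-4-[(triethylsilyl)oxy]undeca-2,5,9-trienoate, via alkenylalane 15 (not isolated)
Conditions: i-Bu2AlH, HMPA, THF, 0 °C; then ICH2B(pin), 0 °C → rt
Reagents that add atoms: 2-(iodomethyl)-4,4,5,5-tetramethyl-1,3,2-dioxaborolane, CC1(C)OB(CI)OC1(C)C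
Why: Conjugate syn-hydroalumination of the ynoate gives the α-aluminated enoate, which is alkylated at carbon by the iodomethylboronate (ate complex, 1,2-shift), so C6 ends cis to the ester as the later lactonisation requires, and C13 arrives already bonded to boron.

**Step 11**
Reactants: 16 methyl (2Z,4R,5E,9E)-6,10-bis({[tert-butyl(diphenyl)silyl]oxy}methyl)-11-(1,3-dioxolan-2-yl)-2-[(4,4,5,5-tetramethyl-1,3,2-dioxaborolan-2-yl)methyl]-4-[(triethylsilyl)oxy]undeca-2,5,9-trienoate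
Product: 19 (3aR,4S,6E,10E,11aR)-6,10-bis({[tert-butyl(diphenyl)silyl]oxy}methyl)-4-hydroxy-3-methylidene-3a,4,5,8,9,11a-hexahydrocyclodeca[b]furan-2(3H)-one, via butenolide boronate acetal 17 (not isolated), via butenolide boronate aldehyde 18 (not isolated)
Conditions: Sc(OTf)3 (20 mol %), MeCN/H2O 20:1, 0.002 M, 0 → 40 °C
Reagents that add atoms: water, O
Why: Proposed new method: Sc(OTf)3 in wet MeCN cleaves the triethylsilyl ether, the freed (Z)-γ-hydroxy ester lactonises at once to the α-(borylmethyl)butenolide 17 (lactone ring), the slower dioxolane hydrolysis then unmasks the C8 aldehyde 18, and the Lewis-acid-activated allylboronate adds to it through a six-membered chair transition state on the face of C7 anti to the C5 chain (trans lactone, 7R) with the aldehyde chain equatorial (8S carbinol), closing the ten-membered ring and regenerating the methylidene by allyl transposition; the closest known reactions are the Sc(OTf)3-catalysed addition of 2-alkoxycarbonyl allylboronates to aldehydes with lactonisation and the trans-selective Barbier addition of 3-(bromomethyl)furan-2(5H)-ones to aldehydes, neither of which has been used to close a medium ring.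

**Step 12**
Reactants: 19 (3aR,4S,6E,10E,11aR)-6,10-bis({[tert-butyl(diphenyl)silyl]oxy}methyl)-4-hydroxy-3-methylidene-3a,4,5,8,9,11a-hexahydrocyclodeca[b]furan-2(3H)-one; 20 (2Z)-2-methylbut-2-enoic acid (angelic acid)
Product: 21 (3aR,4R,6E,10E,11aR)-6,10-bis({[tert-butyl(diphenyl)silyl]oxy}methyl)-3-methylidene-2-oxo-2,3,3a,4,5,8,9,11a-octahydrocyclodeca[b]furan-4-yl (2Z)-2-methylbut-2-enoate
Conditions: PPh3/DIAD (premixed), toluene, 0 °C → rt
Reagents that add atoms: none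
Why: Mitsunobu esterification displaces the activated C8 oxygen by angelate with SN2 inversion, turning the 8S carbinol into the 8R ester, and the amine-free conditions avoid angelate-to-tiglate isomerisation.

**Step 13**
Reactants: 21 (3aR,4R,6E,10E,11aR)-6,10-bis({[tert-butyl(diphenyl)silyl]oxy}methyl)-3-methylidene-2-oxo-2,3,3a,4,5,8,9,11a-octahydrocyclodeca[b]furan-4-yl (2Z)-2-methylbut-2-enoate
Product: 22 (3aR,4R,6E,10E,11aR)-6,10-bis(hydroxymethyl)-3-methylidene-2-oxo-2,3,3a,4,5,8,9,11a-octahydrocyclodeca[b]furan-4-yl (2Z)-2-methylbut-2-enoate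
Conditions: HF·pyridine, pyridine, THF, 0 °C → rt
Reagents that add atoms: none
Why: Buffered fluoride cleaves the two primary silyl ethers (desilylation) while leaving the methylidene lactone and the angelate intact.

**Compound list**
1 | but-2-yne-1,4-diol | OCC#CCO | starting material
2 | 4-{[tert-butyl(diphenyl)silyl]oxy}but-2-yn-1-ol | OCC#CCO[Si](c1ccccc1)(c1ccccc1)C(C)(C)C | intermediate
3 | sodium cyclic vinylalanate (Al bonded to O1 and C3 of the butenyl unit, two 2-methoxyethoxy ligands) | COCCO[Al-]1(OCCOC)OCC=C1CO[Si](c2ccccc2)(c2ccccc2)C(C)(C)C.[Na+] | intermediate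
4 | (2Z)-4-{[tert-butyl(diphenyl)silyl]oxy}-3-iodobut-2-en-1-ol | OC/C=C(\I)CO[Si](c1ccccc1)(c1ccccc1)C(C)(C)C | intermediate
5 | (2Z)-4-{[tert-butyl(diphenyl)silyl]oxy}-3-iodobut-2-enal | O=C/C=C(\I)CO[Si](c1ccccc1)(c1ccccc1)C(C)(C)C | intermediate
6 | tert-butyl{[(2Z)-2-iodopenta-2,4-dien-1-yl]oxy}diphenylsilane | C=C/C=C(\I)CO[Si](c1ccccc1)(c1ccccc1)C(C)(C)C | intermediate
7 | (1,3-dioxolan-2-ylmethyl)magnesium bromide | Br[Mg]CC1OCCO1 | starting material
8 | tert-butyl{[(2E)-2-(1,3-dioxolan-2-ylmethyl)penta-2,4-dien-1-yl]oxy}diphenylsilane | C=C/C=C(\CC1OCCO1)CO[Si](c1ccccc1)(c1ccccc1)C(C)(C)C | intermediate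
9 | 9-[(3E)-4-({[tert-butyl(diphenyl)silyl]oxy}methyl)-5-(1,3-dioxolan-2-yl)pent-3-en-1-yl]-9-borabicyclo[3.3.1]nonane | B1(CC/C=C(\CC2OCCO2)CO[Si](c2ccccc2)(c2ccccc2)C(C)(C)C)C2CCCC1CCC2 | intermediate
10 | (2E,6E)-3,7-bis({[tert-butyl(diphenyl)silyl]oxy}methyl)-8-(1,3-dioxolan-2-yl)octa-2,6-dien-1-ol | OC/C=C(\CC/C=C(\CC1OCCO1)CO[Si](c1ccccc1)(c1ccccc1)C(C)(C)C)CO[Si](c1ccccc1)(c1ccccc1)C(C)(C)C | intermediate
11 | (2E,6E)-3,7-bis({[tert-butyl(diphenyl)silyl]oxy}methyl)-8-(1,3-dioxolan-2-yl)octa-2,6-dienal | O=C/C=C(\CC/C=C(\CC1OCCO1)CO[Si](c1ccccc1)(c1ccccc1)C(C)(C)C)CO[Si](c1ccccc1)(c1ccccc1)C(C)(C)C | intermediate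
12 | methyl prop-2-ynoate (methyl propiolate) | C#CC(=O)OC | starting material
13 | methyl (4R,5E,9E)-6,10-bis({[tert-butyl(diphenyl)silyl]oxy}methyl)-11-(1,3-dioxolan-2-yl)-4-hydroxyundeca-5,9-dien-2-ynoate | COC(=O)C#C[C@H](O)/C=C(\CC/C=C(\CC1OCCO1)CO[Si](c1ccccc1)(c1ccccc1)C(C)(C)C)CO[Si](c1ccccc1)(c1ccccc1)C(C)(C)C | intermediate
14 | methyl (4R,5E,9E)-6,10-bis({[tert-butyl(diphenyl)silyl]oxy}methyl)-11-(1,3-dioxolan-2-yl)-4-[(triethylsilyl)oxy]undeca-5,9-dien-2-ynoate | COC(=O)C#C[C@H](O[Si](CC)(CC)CC)/C=C(\CC/C=C(\CC1OCCO1)CO[Si](c1ccccc1)(c1ccccc1)C(C)(C)C)CO[Si](c1ccccc1)(c1ccccc1)C(C)(C)C | intermediate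
15 | methyl (4R,5E,9E)-2-(diisobutylalumanyl)-…-4-[(triethylsilyl)oxy]undeca-2,5,9-trienoate (Al cis to H3, ester cis to C4) | COC(=O)/C([Al](CC(C)C)CC(C)C)=C\[C@H](O[Si](CC)(CC)CC)/C=C(\CC/C=C(\CC1OCCO1)CO[Si](c1ccccc1)(c1ccccc1)C(C)(C)C)CO[Si](c1ccccc1)(c1ccccc1)C(C)(C)C | intermediate
16 | methyl (2Z,4R,5E,9E)-6,10-bis({[tert-butyl(diphenyl)silyl]oxy}methyl)-11-(1,3-dioxolan-2-yl)-2-[(4,4,5,5-tetramethyl-1,3,2-dioxaborolan-2-yl)methyl]-4-[(triethylsilyl)oxy]undeca-2,5,9-trienoate | COC(=O)/C(CB1OC(C)(C)C(C)(C)O1)=C\[C@H](O[Si](CC)(CC)CC)/C=C(\CC/C=C(\CC1OCCO1)CO[Si](c1ccccc1)(c1ccccc1)C(C)(C)C)CO[Si](c1ccccc1)(c1ccccc1)C(C)(C)C | intermediate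
17 | (5R)-5-[(1E,5E)-2,6-bis({[tert-butyl(diphenyl)silyl]oxy}methyl)-7-(1,3-dioxolan-2-yl)hepta-1,5-dien-1-yl]-3-[(4,4,5,5-tetramethyl-1,3,2-dioxaborolan-2-yl)methyl]furan-2(5H)-one | O=C1O[C@H](/C=C(\CC/C=C(\CC2OCCO2)CO[Si](c2ccccc2)(c2ccccc2)C(C)(C)C)CO[Si](c2ccccc2)(c2ccccc2)C(C)(C)C)C=C1CB1OC(C)(C)C(C)(C)O1 | intermediate
18 | (5R)-5-[(1E,5E)-2,6-bis({[tert-butyl(diphenyl)silyl]oxy}methyl)-7-oxohepta-1,5-dien-1-yl]-3-[(4,4,5,5-tetramethyl-1,3,2-dioxaborolan-2-yl)methyl]furan-2(5H)-one | O=C1O[C@H](/C=C(\CC/C=C(\CC=O)CO[Si](c2ccccc2)(c2ccccc2)C(C)(C)C)CO[Si](c2ccccc2)(c2ccccc2)C(C)(C)C)C=C1CB1OC(C)(C)C(C)(C)O1 | intermediate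
19 | (3aR,4S,6E,10E,11aR)-6,10-bis({[tert-butyl(diphenyl)silyl]oxy}methyl)-4-hydroxy-3-methylidene-3a,4,5,8,9,11a-hexahydrocyclodeca[b]furan-2(3H)-one (trans lactone, 8S alcohol) | C=C1C(=O)O[C@@H]2/C=C(/CO[Si](c3ccccc3)(c3ccccc3)C(C)(C)C)CC/C=C(/CO[Si](c3ccccc3)(c3ccccc3)C(C)(C)C)C[C@H](O)[C@@H]12 | intermediate
20 | (2Z)-2-methylbut-2-enoic acid (angelic acid) | C/C=C(/C)C(=O)O | starting material
21 | (3aR,4R,6E,10E,11aR)-6,10-bis({[tert-butyl(diphenyl)silyl]oxy}methyl)-3-methylidene-2-oxo-2,3,3a,4,5,8,9,11a-octahydrocyclodeca[b]furan-4-yl (2Z)-2-methylbut-2-enoate | C=C1C(=O)O[C@@H]2/C=C(/CO[Si](c3ccccc3)(c3ccccc3)C(C)(C)C)CC/C=C(/CO[Si](c3ccccc3)(c3ccccc3)C(C)(C)C)C[C@@H](OC(=O)/C(C)=C\C)[C@@H]12 | intermediate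
22 | (3aR,4R,6E,10E,11aR)-6,10-bis(hydroxymethyl)-3-methylidene-2-oxo-2,3,3a,4,5,8,9,11a-octahydrocyclodeca[b]furan-4-yl (2Z)-2-methylbut-2-enoate | C=C1C(=O)O[C@@H]2/C=C(/CO)CC/C=C(/CO)C[C@@H](OC(=O)/C(C)=C\C)[C@@H]12 | target

**Step count and risks**
Total: 13 steps. Longest linear sequence: 13 steps (1 → 22; iodide 4 is used twice).

Step 11 is the most likely to fail. The ten-membered ring may not close in competition with oligomerisation. If the aldehyde is freed before lactonisation, the acyclic boronate could add first and give the 8,12-lactone. The face selectivity at C7 and C8 rests on a chair model for an unprecedented ring size. Fallback: set out from 14 and form the two rings in separate operations with a more nucleophilic allylmetal. Hydroalumination (i-Bu2AlH, HMPA) is quenched with paraformaldehyde to give the (2Z)-2-(hydroxymethyl) enoate F1. Appel bromination (CBr4, PPh3) gives the allylic bromide F2. Sc(OTf)3 in wet MeCN removes the triethylsilyl group, lactonises and frees the aldehyde to give the 3-(bromomethyl)butenolide aldehyde F3. A Nozaki–Hiyama-type Barbier closure with CrCl2 (divalent chromium, THF/DMF, high dilution) forms C7–C8 and comes back to the route at 19.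

Step 10 is the second risk. The aluminated enoate may not capture the iodomethylboronate, or may lose geometry. Fallback: set out from 14 and build the C11–C13 bond by cross-coupling. Syn-hydrostannation (Bu3SnH, PdCl2(PPh3)2) gives the α-stannyl enoate F4. Iododestannylation (I2, CH2Cl2, 0 °C) gives the α-iodo enoate F5 with retention. Negishi coupling with IZnCH2B(pin) (Pd(PPh3)4, zerovalent palladium, THF) comes back to the route at 16.

Step 12 is the third risk. Mitsunobu inversion at the hindered C8 carbinol may be slow or give elimination towards C9. Fallback: set out from 19 and replace the redox condensation by activation and carboxylate displacement. ClCH2SO2Cl/pyridine gives the chloromethanesulfonate F6. Cesium angelate (from 20 and Cs2CO3, 18-crown-6, toluene, 60 °C) displaces it with inversion and comes back to the route at 21.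

**Further compounds**
F1 | step 11 | methyl (2Z,4R,5E,9E)-6,10-bis({[tert-butyl(diphenyl)silyl]oxy}methyl)-11-(1,3-dioxolan-2-yl)-2-(hydroxymethyl)-4-[(triethylsilyl)oxy]undeca-2,5,9-trienoate | COC(=O)/C(CO)=C\[C@H](O[Si](CC)(CC)CC)/C=C(\CC/C=C(\CC1OCCO1)CO[Si](c1ccccc1)(c1ccccc1)C(C)(C)C)CO[Si](c1ccccc1)(c1ccccc1)C(C)(C)C
F2 | step 11 | methyl (2E,4R,5E,9E)-2-(bromomethyl)-6,10-bis({[tert-butyl(diphenyl)silyl]oxy}methyl)-11-(1,3-dioxolan-2-yl)-4-[(triethylsilyl)oxy]undeca-2,5,9-trienoate | COC(=O)/C(CBr)=C\[C@H](O[Si](CC)(CC)CC)/C=C(\CC/C=C(\CC1OCCO1)CO[Si](c1ccccc1)(c1ccccc1)C(C)(C)C)CO[Si](c1ccccc1)(c1ccccc1)C(C)(C)C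
F3 | step 11 | (5R)-3-(bromomethyl)-5-[(1E,5E)-2,6-bis({[tert-butyl(diphenyl)silyl]oxy}methyl)-7-oxohepta-1,5-dien-1-yl]furan-2(5H)-one | O=C1O[C@H](/C=C(\CC/C=C(\CC=O)CO[Si](c2ccccc2)(c2ccccc2)C(C)(C)C)CO[Si](c2ccccc2)(c2ccccc2)C(C)(C)C)C=C1CBr
F4 | step 10 | methyl (2E,4R,5E,9E)-6,10-bis({[tert-butyl(diphenyl)silyl]oxy}methyl)-11-(1,3-dioxolan-2-yl)-2-(tributylstannyl)-4-[(triethylsilyl)oxy]undeca-2,5,9-trienoate | COC(=O)/C([Sn](CCCC)(CCCC)CCCC)=C\[C@H](O[Si](CC)(CC)CC)/C=C(\CC/C=C(\CC1OCCO1)CO[Si](c1ccccc1)(c1ccccc1)C(C)(C)C)CO[Si](c1ccccc1)(c1ccccc1)C(C)(C)C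
F5 | step 10 | methyl (2E,4R,5E,9E)-6,10-bis({[tert-butyl(diphenyl)silyl]oxy}methyl)-11-(1,3-dioxolan-2-yl)-2-iodo-4-[(triethylsilyl)oxy]undeca-2,5,9-trienoate | COC(=O)/C(I)=C\[C@H](O[Si](CC)(CC)CC)/C=C(\CC/C=C(\CC1OCCO1)CO[Si](c1ccccc1)(c1ccccc1)C(C)(C)C)CO[Si](c1ccccc1)(c1ccccc1)C(C)(C)C
F6 | step 12 | (3aS,4S,6E,10E,11aR)-6,10-bis({[tert-butyl(diphenyl)silyl]oxy}methyl)-3-methylidene-2-oxo-2,3,3a,4,5,8,9,11a-octahydrocyclodeca[b]furan-4-yl chloromethanesulfonate | C=C1C(=O)O[C@@H]2/C=C(/CO[Si](c3ccccc3)(c3ccccc3)C(C)(C)C)CC/C=C(/CO[Si](c3ccccc3)(c3ccccc3)C(C)(C)C)C[C@H](OS(=O)(=O)CCl)[C@@H]12
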